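**Retrosynthetic overview**
- Target ⇒ free the phenol (acetate removal) ⇒ ester C–O disconnection at O8: (8S)-8-hydroxybulnesol + (E)-4-acetoxy-3-methoxycinnamic acid.
- (8S)-8-Hydroxybulnesol ⇒ C8–O bond made by hydroxyl-directed γ-C–H oxygenation of bulnesol: the C11–OH carries a transient diethylsilyl tether, C8–H → C8–Si → C8–O with retention.
- Ring order: no carbocycle is built. The five- and seven-membered rings and C4, C5, C7 come with bulnesol; only a temporary five-membered oxasilolane ring (O11–Si–C8) is closed and then opened by oxidation. C8 is the only new stereocentre.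

Assumption: (−)-bulnesol, the (4S,5S,7R)-guai-1(10)-en-11-ol of guaiac wood oil, is bought as the single natural enantiomer.
Numbering used (guaiane): C1=C10 alkene, methyls on C4 and C10, C5 ring-fusion CH, C7 carries C11(CH3)2OH, C8 lies between C7 and C9.

**Step 1**
Reactants: 1 (−)-bulnesol; 2 diethylsilane
Product: 5 (8S)-8-hydroxybulnesol, via hydrosilyl ether 3 (not isolated), via oxasilolane 4 (not isolated)
Conditions: (a) 2 (1.5 equiv), [Ir(cod)OMe]2 (0.5 mol%), THF, rt, then evaporate; (b) [Ir(cod)OMe]2 (2 mol%), Me4phen (3,4,7,8-tetramethyl-1,10-phenanthroline, 5 mol%), norbornene (1.5 equiv), THF, 100 °C; (c) t-BuOOH, CsOH·H2O, TBAF, DMF, 60 °C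
Reagents that add atoms: tert-butyl hydroperoxide CC(C)(C)OO
Why: Proposed new method: hydroxyl-directed γ-C–H oxygenation of a homoallylic ring methylene — the Si–H of 3 adds to iridium, C8–H is cleaved through a six-membered iridacycle and C–Si reductive elimination closes the trans-fused oxasilolane 4 (the C11 methyls are β and cannot react; of the four γ-hydrogens the pseudo-equatorial C8–H trans to the C7 side chain is the least hindered, C6 being shielded by the ring-fusion methine C5), then nucleophilic hydroperoxide oxidation of Tamao–Fleming type converts C8–Si into C8–O with retention and leaves the tetrasubstituted alkene alone, which sets C8 as S; closest known reaction type: iridium/phenanthroline-catalysed γ-silylation of secondary C–H bonds in hydrosilyl ethers of tertiary alcohols followed by Tamao–Fleming oxidation to 1,3-diols, not yet shown for a medium-ring homoallylic methylene with a competing second γ-methylene.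

**Step 2**
Reactants: 5 (8S)-8-hydroxybulnesol; 6 (E)-4-acetoxy-3-methoxycinnamic acid
Product: 7 8-O-[(E)-4-O-acetylferuloyl]-(8S)-8-hydroxybulnesol
Conditions: 6 (1.5 equiv), DIC (1.6 equiv), DMAP (0.2 equiv), CH2Cl2, 0 °C to rt
Reagents that add atoms: none
Why: Steglich esterification acylates only the secondary C8 hydroxyl because the tertiary C11 hydroxyl is too hindered, and since the acyl–O bond is formed the C8–O bond and all stereocentres are untouched.

**Step 3**
Reactants: 7 8-O-[(E)-4-O-acetylferuloyl]-(8S)-8-hydroxybulnesol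
Product: 8 target, 8-O-(E)-feruloyl-(8S)-8-hydroxybulnesol
Conditions: pyrrolidine (5 equiv), CH2Cl2, 0 °C to rt, 1 h
Reagents that add atoms: none
Why: Chemoselective aminolysis — the activated aryl acetate reacts with pyrrolidine far faster than the hindered alkyl cinnamate, so the phenol is freed without touching the ester, the E-alkene or any stereocentre.

**Compound list**
1 | (−)-bulnesol, 2-[(3S,3aS,5R)-3,8-dimethyl-1,2,3,3a,4,5,6,7-octahydroazulen-5-yl]propan-2-ol | CC1=C2CC[C@H](C)[C@@H]2C[C@@H](CC1)C(C)(C)O | starting material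
2 | diethylsilane | CC[SiH2]CC | starting material
3 | bulnesol O-diethyl(hydrido)silyl ether (O11–SiHEt2; ring stereocentres as in 1) | CC1=C2CC[C@H](C)[C@@H]2C[C@@H](CC1)C(C)(C)O[SiH](CC)CC | intermediate
4 | trans-fused 2,2-diethyl-1-oxa-2-silacyclopentane across C7–C8 of bulnesol (ring O11–Si–C8–C7–C11; Si on C8 trans to the C7 side chain; guaiane 4S,5S,7R,8S) | CC[Si]1(CC)[C@H]2CC(C)=C3CC[C@H](C)[C@@H]3C[C@@H]2C(C)(C)O1 | intermediate
5 | (8S)-8-hydroxybulnesol, (3S,3aS,5S,6S)-5-(2-hydroxypropan-2-yl)-3,8-dimethyl-1,2,3,3a,4,5,6,7-octahydroazulen-6-ol (8-OH trans to the C7 side chain, cis to H-5) | O[C@H]1CC(C)=C2CC[C@H](C)[C@@H]2C[C@@H]1C(C)(C)O | intermediate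
6 | (E)-4-acetoxy-3-methoxycinnamic acid (O-acetylferulic acid) | COc1cc(/C=C/C(=O)O)ccc1OC(C)=O | starting material
7 | (3S,3aS,5S,6S)-5-(2-hydroxypropan-2-yl)-3,8-dimethyl-1,2,3,3a,4,5,6,7-octahydroazulen-6-yl (E)-3-(4-acetoxy-3-methoxyphenyl)prop-2-enoate | COc1cc(/C=C/C(=O)O[C@H]2CC(C)=C3CC[C@H](C)[C@@H]3C[C@@H]2C(C)(C)O)ccc1OC(C)=O | intermediate
8 | (3S,3aS,5S,6S)-5-(2-hydroxypropan-2-yl)-3,8-dimethyl-1,2,3,3a,4,5,6,7-octahydroazulen-6-yl (E)-3-(4-hydroxy-3-methoxyphenyl)prop-2-enoate (CNP0241038.1) | COc1cc(/C=C/C(=O)O[C@H]2CC(C)=C3CC[C@H](C)[C@@H]3C[C@@H]2C(C)(C)O)ccc1O | target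

**Totals**
Total step count: 3. Longest linear sequence: 3 steps (1 → 5 → 7 → 8).

**Steps most likely to fail, with fallbacks**

Step 1 (the proposed new step). Risks are C6 versus C8 site selection, the choice between the two C8 hydrogens, and slow turnover on a ring methylene. The fallback uses known chemistry, sets out from 1 and comes back at 5, and makes the C8–O bond by alkene hydroboration instead of C–H silylation. Compound 1 is silylated with chloro(iodomethyl)dimethylsilane and imidazole in DMF to the bulnesol (iodomethyl)dimethylsilyl ether F1. Photoinduced Pd(OAc)2/Xantphos-catalysed radical-relay desaturation (Cs2CO3, benzene, blue light, rt) moves a hydrogen to the silylmethyl radical and, after β-hydride elimination, gives the 7,8-didehydrobulnesol trimethylsilyl ether F2. Hydroboration with BH3·SMe2 (THF, 0 °C) from the less hindered face, that of H-5, followed by NaBO3·4H2O adds H to C7 and OH to C8 syn. This puts the hydroxyl trans to the side chain in the 8-hydroxybulnesol 11-O-trimethylsilyl ether F3. K2CO3 in MeOH removes the silyl group to give 5.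

Step 2. Risks are the hindered secondary alcohol, N-acylurea formation and acetyl transfer from the aryl acetate. The fallback sets out from 5 and comes back at 8, bypassing 7, and builds the cinnamate C=C bond after the ester. Compound 5 is heated with Meldrum's acid in toluene at 100 °C (acyl ketene) to the 8-O-malonic half-ester F4. Knoevenagel–Doebner condensation of F4 with vanillin (pyridine, cat. piperidine, 60 °C) then gives the (E)-ferulate 8 with decarboxylation and needs no phenol protection.

Step 3. Risks are aminolysis or aza-Michael addition at the cinnamate and partial ester loss. The fallback sets out from 5 and comes back at 8 with no protecting group on the phenol. Compound 5 is treated with acryloyl chloride and Et3N in CH2Cl2 at 0 °C to give the 8-O-acrylate F5. A Mizoroki–Heck coupling of F5 with 4-iodo-2-methoxyphenol (Pd(OAc)2, P(o-tol)3, Et3N, DMF, 90 °C) then forms the (E)-ferulate 8 directly; the tetrasubstituted ring alkene is inert.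

**Further compounds**
F1 | step 1 | bulnesol O-(iodomethyl)dimethylsilyl ether | CC1=C2CC[C@H](C)[C@@H]2C[C@@H](CC1)C(C)(C)O[Si](C)(C)CI
F2 | step 1 | 7,8-didehydrobulnesol O-trimethylsilyl ether (guaia-1(10),7-dien-11-ol trimethylsilyl ether) | CC1=C2CC[C@H](C)[C@@H]2CC(=CC1)C(C)(C)O[Si](C)(C)C
F3 | step 1 | (8S)-8-hydroxybulnesol 11-O-trimethylsilyl ether | O[C@H]1CC(C)=C2CC[C@H](C)[C@@H]2C[C@@H]1C(C)(C)O[Si](C)(C)C
F4 | step 2 | (8S)-8-hydroxybulnesol 8-O-(carboxyacetyl) ester (malonic half-ester) | OC(=O)CC(=O)O[C@H]1CC(C)=C2CC[C@H](C)[C@@H]2C[C@@H]1C(C)(C)O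
F5 | step 3 | (8S)-8-hydroxybulnesol 8-O-acrylate | C=CC(=O)O[C@H]1CC(C)=C2CC[C@H](C)[C@@H]2C[C@@H]1C(C)(C)O
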